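**Plan**

- Numbering: C1 carries the aryl group, C2 the hydroxymethyl, C3 the formyl group, C4 is the alkene CH; ring A is C4a, C5, C6, C7, C8, C8a; ring B is C1 to C4 with C4a and C8a.
- Retrosynthetic cuts, in order: C3–C4 (aldol condensation, ring B); C8–C8a (6π closure of a dienylketene from a 4-alkenyl-2,3-dimethoxycyclobutenone, ring A); C4a–C5 (Stille coupling); C4–C4a (acetylide acylation); C2–C3 (enolate allylation); C1–C8a (conjugate alkynylation).
- Enabling feature: ring A has three adjacent oxygens on C6, C7 and C8 between the carbon-bearing C4a and C8a. A squarate-derived dienylketene delivers exactly this (squarate methoxy groups to O6 and O7, ketene oxygen to O8, alkene carbons to C4a and C8a).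
- Forward: guaiacyl ring bought as O-benzylvanillin, then the acyclic C1/C2 chain, ynoate, α-stannyl enoate, coupling to the chlorocyclobutenone, ring A by thermal benzannulation, ring B last by aldol condensation.
- Stereochemistry: C1 from a ligand-controlled rhodium-catalysed conjugate alkynylation, C2 from an oxazolidinone-controlled enolate allylation; neither is touched later, giving (1S,2R).

Key step: step 13

Remark: the acetal carbon of the 2-methoxyoxolane (steps 7 to 18) and the ring CH of the cyclobutenone (steps 10 to 12) are carried as epimer mixtures because both centres are erased later, and the bisphosphine antipode in step 2 is the one that gives (S)-5, its sense to be confirmed by correlation on the first run.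

**Route**

Step 1
Reactants: 1 4-(benzyloxy)-3-methoxybenzaldehyde (O-benzylvanillin); 2 Meldrum's acid
Product: 3 5-[4-(benzyloxy)-3-methoxybenzylidene]-2,2-dimethyl-1,3-dioxane-4,6-dione
Conditions: pyrrolidine (10 mol%), AcOH (10 mol%), PhMe, rt
Reagents that add atoms: none
Why: Knoevenagel condensation of a non-enolisable aryl aldehyde with the strongly acidic cyclic malonate should go to completion at room temperature, and the symmetric acceptor has no alkene geometry to control.

Step 2
Reactants: 3 arylidene Meldrum's acid; 4 ethynyltrimethylsilane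
Product: 5 5-{(1S)-1-[4-(benzyloxy)-3-methoxyphenyl]-3-(trimethylsilyl)prop-2-yn-1-yl}-2,2-dimethyl-1,3-dioxane-4,6-dione
Conditions: Rh(acac)(C2H4)2 (5 mol%), 3,5-xylyl-MeO-BIPHEP (6 mol%, antipode giving the S adduct), 4 (3 equiv), 1,4-dioxane, rt to 40 °C
Reagents that add atoms: none
Why: Rhodium-catalysed asymmetric conjugate alkynylation of an arylidene Meldrum's acid, in which a rhodium acetylide from the silylacetylene adds to the doubly activated alkene, the chiral bisphosphine selects the face of the benzylidene carbon and so sets C1, and the bulky silyl group holds back alkyne dimerisation.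

Step 3
Reactants: 5 alkynylated Meldrum's acid
Product: 7 (3R)-3-[4-(benzyloxy)-3-methoxyphenyl]pent-4-ynoic acid, via silylated acid 6 (not isolated)
Conditions: DMF/H2O (10:1), 100 °C; then K2CO3 (2.5 equiv), MeOH, rt; aq. HCl work-up
Reagents that add atoms: water, O
Why: Hydrolytic opening of the monosubstituted Meldrum's acid with loss of acetone, followed by thermal decarboxylation, should give the monoacid, and carbonate in methanol then removes the alkynyl silyl group (protodesilylation) without touching C1, whose descriptor changes from S to R only because the alkyne loses silicon.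

Step 4
Reactants: 7 pentynoic acid; 8 (4S)-4-benzyl-1,3-oxazolidin-2-one
Product: 10 (4S)-4-benzyl-3-{(3R)-3-[4-(benzyloxy)-3-methoxyphenyl]pent-4-ynoyl}-1,3-oxazolidin-2-one, via mixed anhydride 9 (not isolated)
Conditions: t-BuCOCl, Et3N, THF, −20 °C; then LiCl, 8, rt
Reagents that add atoms: none
Why: N-acylation of the oxazolidinone through the pivalic mixed anhydride under the LiCl/Et3N protocol needs no strong base that could touch the terminal alkyne, and any minor C1 antipode from step 2 becomes a separable diastereomer once the auxiliary is attached.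

Step 5
Reactants: 10 N-acyl oxazolidinone
Product: 12 (4S)-4-benzyl-3-[(2S)-2-{(1R)-1-[4-(benzyloxy)-3-methoxyphenyl]prop-2-yn-1-yl}pent-4-enoyl]-1,3-oxazolidin-2-one, via sodium enolate 11 (not isolated)
Conditions: NaN(SiMe3)2 (1.1 equiv), THF, −78 °C; allyl iodide (3 equiv), −78 to −40 °C
Reagents that add atoms: allyl iodide, C=CCI
Why: Evans alkylation, in which the chelated (Z)-sodium enolate is allylated on the face opposite the benzyl group of the (4S)-auxiliary, sets C2 as (2S) under auxiliary control regardless of the neighbouring C1 centre, the imide α-proton being far more acidic than the alkyne or benzylic C–H.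

Step 6
Reactants: 12 allylated imide
Product: 13 (2S)-2-{(1R)-1-[4-(benzyloxy)-3-methoxyphenyl]prop-2-yn-1-yl}pent-4-en-1-ol
Conditions: LiBH4, MeOH (1.1 equiv), Et2O, 0 °C
Reagents that add atoms: none
Why: Reductive cleavage of the N-acyl oxazolidinone by LiBH4 should give the primary alcohol (the future C2 hydroxymethyl) and return the auxiliary, with no risk to C2 because no enolisable carbonyl remains.

Step 7
Reactants: 13 pentenol
Product: 15 (4S)-4-{(1R)-1-[4-(benzyloxy)-3-methoxyphenyl]prop-2-yn-1-yl}-2-methoxyoxolane, via lactol 14 (not isolated)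
Conditions: OsO4 (2 mol%), NaIO4 (4 equiv), 2,6-lutidine, dioxane/H2O (3:1), rt; extractive work-up; then MeOH, PPTS (cat.), rt
Reagents that add atoms: methanol, CO
Why: Lemieux–Johnson cleavage of the terminal alkene (much faster than any reaction at the alkyne) gives the γ-hydroxy aldehyde, which closes to the five-membered lactol and is fixed by acid-catalysed acetalisation in methanol, so that one group masks both the C2 hydroxymethyl and the future formyl carbon.

Step 8
Reactants: 15 alkynyl methoxyoxolane
Product: 17 methyl (4S)-4-[4-(benzyloxy)-3-methoxyphenyl]-4-[(3S)-5-methoxyoxolan-3-yl]but-2-ynoate, via lithium acetylide 16 (not isolated)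
Conditions: n-BuLi (1.0 equiv), THF, −78 °C; ClCO2Me (1.5 equiv), −78 °C; cold aq. NH4Cl quench
Reagents that add atoms: methyl chloroformate, COC(=O)Cl
Why: C-acylation of a lithium acetylide with a chloroformate gives the ynoate (C4 attached to C4a), and an exact charge of base with a cold quench avoids base-mediated ynoate-to-allenoate isomerisation, which would erase C1.

Step 9
Reactants: 17 ynoate
Product: 18 methyl (2E,4R)-4-[4-(benzyloxy)-3-methoxyphenyl]-4-[(3S)-5-methoxyoxolan-3-yl]-2-(tributylstannyl)but-2-enoate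
Conditions: Bu3SnH (1.2 equiv), Pd(PPh3)4 (3 mol%), THF, 0 °C to rt
Reagents that add atoms: tributyltin hydride, CCCC[SnH](CCCC)CCCC
Why: Palladium-catalysed hydrostannation of an alkynoate is a syn addition that places tin on the ester-bearing carbon and hydrogen on the carbon next to the branched C1, giving the (E)-α-stannyl enoate in which the future C8a carries its hydrogen cis to tin.

Step 10
Reactants: 19 dimethyl squarate
Product: 20 4-hydroxy-2,3-dimethoxycyclobut-2-en-1-one
Conditions: LiAlH(OtBu)3 (1.05 equiv), THF, −78 to −20 °C; neutral work-up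
Reagents that add atoms: none
Why: Mono-reduction of one squarate carbonyl by the hindered alkoxyaluminium hydride should stop at the 4-hydroxycyclobutenone because the remaining carbonyl is a deactivated vinylogous ester, and a neutral work-up avoids acid-induced loss of methanol.

Step 11
Reactants: 20 hydroxycyclobutenone
Product: 21 4-chloro-2,3-dimethoxycyclobut-2-en-1-one
Conditions: PPh3 (1.2 equiv), CCl4 (3 equiv), CH2Cl2, 0 °C to rt; used at once
Reagents that add atoms: carbon tetrachloride, ClC(Cl)(Cl)Cl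
Why: Appel chlorination converts the allylic α-ketol into the allylic chloride under neutral conditions, which matters because the C4 oxygen ionises readily under acid, and the chloride is the leaving group that zerovalent palladium needs in the next step.

Step 12
Reactants: 18 α-stannyl enoate; 21 chlorocyclobutenone
Product: 22 methyl (2Z,4S)-4-[4-(benzyloxy)-3-methoxyphenyl]-2-(2,3-dimethoxy-4-oxocyclobut-2-en-1-yl)-4-[(3S)-5-methoxyoxolan-3-yl]but-2-enoate
Conditions: Pd2(dba)3 (2.5 mol%), tri(2-furyl)phosphine (10 mol%), CuI (10 mol%), NMP, rt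
Reagents that add atoms: none
Why: Stille coupling of a 4-chlorocyclobutenone with an alkenylstannane, in which oxidative addition gives an oxocyclobutenyl palladium species, CuI speeds transfer of the hindered α-ester alkenyl group from tin, and reductive elimination at the unsubstituted ring carbon with retention of alkene geometry forms the C4a–C5 bond, the mixture being kept at room temperature so that the cyclobutenone can be isolated before it ring-opens.

Step 13
Reactants: 22 4-alkenyl-2,3-dimethoxycyclobutenone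
Product: 25 methyl 2-{(S)-[4-(benzyloxy)-3-methoxyphenyl][(3S)-5-methoxyoxolan-3-yl]methyl}-3-hydroxy-4,5-dimethoxybenzoate, via dienylketene 23 (not isolated), via cyclohexadienone 24 (not isolated)
Conditions: PhMe (0.01 M, degassed), 100 °C
Reagents that add atoms: none
Why: Heating breaks the carbonyl–CH bond of the cyclobutenone in a conrotatory 4π electrocyclic opening to give dienylketene 23, and a disrotatory 6π electrocyclisation then joins the ketene carbon (future C8) to the alkene terminus (future C8a) to give cyclohexadienone 24, which enolises to phenol 25. The closest known reaction type is the thermal ring expansion of 4-alkenyl- and 4-arylcyclobutenones to phenols through dienylketenes, including those made by coupling 4-chlorocyclobutenones with alkenylstannanes. Ring A closes in this 6π electrocyclic mode with all six ring atoms drawn from the dienylketene, so the regiochemistry is fixed by connectivity: the squarate methoxy groups end on C6 and C7, the ketene oxygen on C8, the ester on C4a and the C1/C2 chain on C8a. No stereocentre is created, since the sp3 carbon of 24 is lost on tautomerisation, both ring CH epimers of 22 converge, and C1 and C2 are spectators under neutral thermolysis. The selectivity needed is inward rotation of the alkenyl group on ring opening; the outward-rotated ketene cannot close and reverts to 22, so reversible opening feeds the productive rotamer, and the alkene geometry of 22 (hydrogen inside, chain outside) keeps the closing terminus unhindered. High dilution in degassed toluene should limit ketene dimerisation and trapping of the ketene by the phenol already formed.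

Step 14
Reactants: 25 ring A phenol
Product: 26 methyl 2-{(S)-[4-(benzyloxy)-3-methoxyphenyl][(3S)-5-methoxyoxolan-3-yl]methyl}-3,4,5-trimethoxybenzoate
Conditions: MeI (3 equiv), K2CO3 (3 equiv), DMF, rt to 40 °C
Reagents that add atoms: iodomethane, CI
Why: Williamson methylation of the C8 hydroxyl, the only acidic O–H in 25, should proceed with iodomethane and carbonate while the ester and acetal stay inert.

Step 15
Reactants: 26 trimethoxy ester
Product: 27 (2-{(S)-[4-(benzyloxy)-3-methoxyphenyl][(3S)-5-methoxyoxolan-3-yl]methyl}-3,4,5-trimethoxyphenyl)methanol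
Conditions: i-Bu2AlH (2.5 equiv), CH2Cl2, −78 to 0 °C; Rochelle salt work-up
Reagents that add atoms: none
Why: Hydride reduction of the aryl methyl ester to the benzylic alcohol by i-Bu2AlH at low temperature leaves the acetal and aryl ethers alone and is the first half of the ester-to-aldehyde change at C4.

Step 16
Reactants: 27 benzylic alcohol
Product: 28 2-{(S)-[4-(benzyloxy)-3-methoxyphenyl][(3S)-5-methoxyoxolan-3-yl]methyl}-3,4,5-trimethoxybenzaldehyde
Conditions: MnO2 (activated, excess), CH2Cl2, rt
Reagents that add atoms: none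
Why: MnO2 oxidises benzylic alcohols selectively to aryl aldehydes without over-oxidation, and no other oxidisable alcohol or free phenol is present at this stage.

Step 17
Reactants: 28 benzyl-protected aldehyde
Product: 29 2-{(S)-(4-hydroxy-3-methoxyphenyl)[(3S)-5-methoxyoxolan-3-yl]methyl}-3,4,5-trimethoxybenzaldehyde
Conditions: H2 (1 atm), Pd/C (10%), EtOAc, rt; stopped at full conversion
Reagents that add atoms: none
Why: Hydrogenolysis of the aryl benzyl ether over Pd/C frees the guaiacyl phenol while no alkene is yet present, and the hindered, electron-rich aryl aldehyde should be reduced far more slowly than the benzyl ether is cleaved.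

Step 18
Reactants: 29 guaiacyl phenol aldehyde
Product: 30 4-hydroxy-2-{(S)-(4-hydroxy-3-methoxyphenyl)[(3S)-5-methoxyoxolan-3-yl]methyl}-3,5-dimethoxybenzaldehyde
Conditions: NaSEt (4 equiv), DMF, 100 °C; aq. HCl work-up
Reagents that add atoms: none
Why: Nucleophilic O-demethylation (SN2 at methyl by thiolate) should select the C7 methoxy because it alone is para to the formyl group and is twisted out of plane by its two neighbours, making its phenoxide the best leaving group, while the guaiacyl methoxy is shielded by the adjacent phenoxide.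

Step 19
Reactants: 30 bis-phenol aldehyde
Product: 32 (3R,4S)-6-hydroxy-4-(4-hydroxy-3-methoxyphenyl)-3-(hydroxymethyl)-5,7-dimethoxy-3,4-dihydronaphthalene-2-carbaldehyde (the target, 1S,2R in the numbering used here), via lactol 31 (not isolated)
Conditions: AcOH/THF/H2O (3:1:1), 45 °C; concentrate; then pyrrolidine (0.3 equiv), AcOH (1 equiv), THF, 40 °C, under argon
Reagents that add atoms: water, O
Why: Aqueous acetic acid hydrolyses the methyl acetal to the lactol, whose open γ-hydroxy aldehyde form is converted by the amine salt into an enamine at C3 that adds to the neighbouring aryl aldehyde (intramolecular aldol condensation closing the six-membered ring B), with dehydration driven by conjugation to ring A and its para hydroxyl, while C1 and C2 are not enolisable and keep their configuration.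

**Compound list**

1 | 4-(benzyloxy)-3-methoxybenzaldehyde (O-benzylvanillin) | COc1cc(C=O)ccc1OCc1ccccc1 | starting material
2 | Meldrum's acid (2,2-dimethyl-1,3-dioxane-4,6-dione) | CC1(C)OC(=O)CC(=O)O1 | starting material
3 | 5-[4-(benzyloxy)-3-methoxybenzylidene]-2,2-dimethyl-1,3-dioxane-4,6-dione | COc1cc(C=C2C(=O)OC(C)(C)OC2=O)ccc1OCc1ccccc1 | intermediate
4 | ethynyltrimethylsilane | C#C[Si](C)(C)C | starting material
5 | 5-{(1S)-1-[4-(benzyloxy)-3-methoxyphenyl]-3-(trimethylsilyl)prop-2-yn-1-yl}-2,2-dimethyl-1,3-dioxane-4,6-dione | C[Si](C)(C)C#C[C@H](c1ccc(OCc2ccccc2)c(OC)c1)C1C(=O)OC(C)(C)OC1=O | intermediate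
6 | (3S)-3-[4-(benzyloxy)-3-methoxyphenyl]-5-(trimethylsilyl)pent-4-ynoic acid | C[Si](C)(C)C#C[C@H](c1ccc(OCc2ccccc2)c(OC)c1)CC(=O)O | intermediate (not isolated)
7 | (3R)-3-[4-(benzyloxy)-3-methoxyphenyl]pent-4-ynoic acid | C#C[C@H](c1ccc(OCc2ccccc2)c(OC)c1)CC(=O)O | intermediate
8 | (4S)-4-benzyl-1,3-oxazolidin-2-one | O=C1N[C@@H](Cc2ccccc2)CO1 | starting material
9 | (3R)-3-[4-(benzyloxy)-3-methoxyphenyl]pent-4-ynoic pivalic anhydride | C#C[C@H](c1ccc(OCc2ccccc2)c(OC)c1)CC(=O)OC(=O)C(C)(C)C | intermediate (not isolated)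
10 | (4S)-4-benzyl-3-{(3R)-3-[4-(benzyloxy)-3-methoxyphenyl]pent-4-ynoyl}-1,3-oxazolidin-2-one | C#C[C@H](c1ccc(OCc2ccccc2)c(OC)c1)CC(=O)N1C(=O)OC[C@@H]1Cc1ccccc1 | intermediate
11 | sodium (Z)-enolate of 10 | C#C[C@H](c1ccc(OCc2ccccc2)c(OC)c1)/C=C(\[O-])N1C(=O)OC[C@@H]1Cc1ccccc1.[Na+] | intermediate (not isolated)
12 | (4S)-4-benzyl-3-[(2S)-2-{(1R)-1-[4-(benzyloxy)-3-methoxyphenyl]prop-2-yn-1-yl}pent-4-enoyl]-1,3-oxazolidin-2-one | C#C[C@H](c1ccc(OCc2ccccc2)c(OC)c1)[C@H](CC=C)C(=O)N1C(=O)OC[C@@H]1Cc1ccccc1 | intermediate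
13 | (2S)-2-{(1R)-1-[4-(benzyloxy)-3-methoxyphenyl]prop-2-yn-1-yl}pent-4-en-1-ol | C#C[C@H](c1ccc(OCc2ccccc2)c(OC)c1)[C@@H](CO)CC=C | intermediate
14 | (4S)-4-{(1R)-1-[4-(benzyloxy)-3-methoxyphenyl]prop-2-yn-1-yl}oxolan-2-ol (lactol, both epimers at C2) | C#C[C@H](c1ccc(OCc2ccccc2)c(OC)c1)[C@@H]1CC(O)OC1 | intermediate (not isolated)
15 | (4S)-4-{(1R)-1-[4-(benzyloxy)-3-methoxyphenyl]prop-2-yn-1-yl}-2-methoxyoxolane (both epimers at C2) | C#C[C@H](c1ccc(OCc2ccccc2)c(OC)c1)[C@@H]1CC(OC)OC1 | intermediate
16 | lithium acetylide of 15 (configuration unchanged) | [Li+].[C-]#C[C@H](c1ccc(OCc2ccccc2)c(OC)c1)[C@@H]1CC(OC)OC1 | intermediate (not isolated)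
17 | methyl (4S)-4-[4-(benzyloxy)-3-methoxyphenyl]-4-[(3S)-5-methoxyoxolan-3-yl]but-2-ynoate | COC(=O)C#C[C@H](c1ccc(OCc2ccccc2)c(OC)c1)[C@@H]1CC(OC)OC1 | intermediate
18 | methyl (2E,4R)-4-[4-(benzyloxy)-3-methoxyphenyl]-4-[(3S)-5-methoxyoxolan-3-yl]-2-(tributylstannyl)but-2-enoate | CCCC[Sn](CCCC)(CCCC)/C(C(=O)OC)=C/[C@H](c1ccc(OCc2ccccc2)c(OC)c1)[C@@H]1CC(OC)OC1 | intermediate
19 | dimethyl squarate (3,4-dimethoxycyclobut-3-ene-1,2-dione) | COC1=C(OC)C(=O)C1=O | starting material
20 | 4-hydroxy-2,3-dimethoxycyclobut-2-en-1-one (racemic) | COC1=C(OC)C(O)C1=O | intermediate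
21 | 4-chloro-2,3-dimethoxycyclobut-2-en-1-one (racemic) | COC1=C(OC)C(Cl)C1=O | intermediate
22 | methyl (2Z,4S)-4-[4-(benzyloxy)-3-methoxyphenyl]-2-(2,3-dimethoxy-4-oxocyclobut-2-en-1-yl)-4-[(3S)-5-methoxyoxolan-3-yl]but-2-enoate (both epimers at the ring CH) | COC(=O)/C(C1C(OC)=C(OC)C1=O)=C\[C@H](c1ccc(OCc2ccccc2)c(OC)c1)[C@@H]1CC(OC)OC1 | intermediate
23 | methyl (2Z,4S)-4-[4-(benzyloxy)-3-methoxyphenyl]-2-[(1E)-2,3-dimethoxy-4-oxobuta-1,3-dien-1-yl]-4-[(3S)-5-methoxyoxolan-3-yl]but-2-enoate (dienylketene) | O=C=C(OC)/C(OC)=C\C(C(=O)OC)=C\[C@H](c1ccc(OCc2ccccc2)c(OC)c1)[C@@H]1CC(OC)OC1 | intermediate (not isolated)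
24 | methyl 6-{(R)-[4-(benzyloxy)-3-methoxyphenyl][(3S)-5-methoxyoxolan-3-yl]methyl}-3,4-dimethoxy-5-oxocyclohexa-1,3-diene-1-carboxylate (ring CH unassigned) | COC(=O)C1=CC(OC)=C(OC)C(=O)C1[C@H](c1ccc(OCc2ccccc2)c(OC)c1)[C@@H]1CC(OC)OC1 | intermediate (not isolated)
25 | methyl 2-{(S)-[4-(benzyloxy)-3-methoxyphenyl][(3S)-5-methoxyoxolan-3-yl]methyl}-3-hydroxy-4,5-dimethoxybenzoate | COC(=O)c1cc(OC)c(OC)c(O)c1[C@H](c1ccc(OCc2ccccc2)c(OC)c1)[C@@H]1CC(OC)OC1 | intermediate
26 | methyl 2-{(S)-[4-(benzyloxy)-3-methoxyphenyl][(3S)-5-methoxyoxolan-3-yl]methyl}-3,4,5-trimethoxybenzoate | COC(=O)c1cc(OC)c(OC)c(OC)c1[C@H](c1ccc(OCc2ccccc2)c(OC)c1)[C@@H]1CC(OC)OC1 | intermediate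
27 | (2-{(S)-[4-(benzyloxy)-3-methoxyphenyl][(3S)-5-methoxyoxolan-3-yl]methyl}-3,4,5-trimethoxyphenyl)methanol | OCc1cc(OC)c(OC)c(OC)c1[C@H](c1ccc(OCc2ccccc2)c(OC)c1)[C@@H]1CC(OC)OC1 | intermediate
28 | 2-{(S)-[4-(benzyloxy)-3-methoxyphenyl][(3S)-5-methoxyoxolan-3-yl]methyl}-3,4,5-trimethoxybenzaldehyde | O=Cc1cc(OC)c(OC)c(OC)c1[C@H](c1ccc(OCc2ccccc2)c(OC)c1)[C@@H]1CC(OC)OC1 | intermediate
29 | 2-{(S)-(4-hydroxy-3-methoxyphenyl)[(3S)-5-methoxyoxolan-3-yl]methyl}-3,4,5-trimethoxybenzaldehyde | O=Cc1cc(OC)c(OC)c(OC)c1[C@H](c1ccc(O)c(OC)c1)[C@@H]1CC(OC)OC1 | intermediate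
30 | 4-hydroxy-2-{(S)-(4-hydroxy-3-methoxyphenyl)[(3S)-5-methoxyoxolan-3-yl]methyl}-3,5-dimethoxybenzaldehyde | O=Cc1cc(OC)c(O)c(OC)c1[C@H](c1ccc(O)c(OC)c1)[C@@H]1CC(OC)OC1 | intermediate
31 | 4-hydroxy-2-{(S)-(4-hydroxy-3-methoxyphenyl)[(3S)-5-hydroxyoxolan-3-yl]methyl}-3,5-dimethoxybenzaldehyde (lactol) | O=Cc1cc(OC)c(O)c(OC)c1[C@H](c1ccc(O)c(OC)c1)[C@@H]1CC(O)OC1 | intermediate (not isolated)
32 | (3R,4S)-6-hydroxy-4-(4-hydroxy-3-methoxyphenyl)-3-(hydroxymethyl)-5,7-dimethoxy-3,4-dihydronaphthalene-2-carbaldehyde | COc1cc([C@H]2c3c(cc(OC)c(O)c3OC)C=C(C=O)[C@@H]2CO)ccc1O | target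

**Totals and risks**

Total step count: 19. Longest linear sequence: 17 steps (steps 1 to 9 and 12 to 19); the cyclobutenone branch (steps 10 and 11) joins at step 12.

Steps most likely to fail:

Step 12. The hindered, electron-poor alkenyl group may transfer too slowly from tin to palladium, so that the activated chloride 21 decomposes first or the coupled cyclobutenone begins to ring-open during the reaction. The fallback changes the nucleophile from tin to zinc. It sets out from 18: iododestannylation (I2, CH2Cl2, 0 °C, retention of geometry) would give the α-iodo enoate methyl (2E,4R)-4-[4-(benzyloxy)-3-methoxyphenyl]-2-iodo-4-[(3S)-5-methoxyoxolan-3-yl]but-2-enoate F1. Zinc insertion (Zn dust, LiCl, THF) would give the alkenylzinc iodide methyl (2E,4R)-4-[4-(benzyloxy)-3-methoxyphenyl]-2-(iodozincio)-4-[(3S)-5-methoxyoxolan-3-yl]but-2-enoate F2. Negishi coupling of this with 21 (Pd2(dba)3, tri(2-furyl)phosphine, THF, rt) would come back to the route at 22. Partial loss of alkene geometry at the zinc stage would be tolerable, since both alkene isomers lead to the same phenol 25, although the isomer with the chain inside would need a higher temperature in step 13.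

Step 11. The C4–O or C4–Cl bond may ionise to an oxygen-stabilised cyclobutenyl cation, which would lose methanol to a cyclobutenedione or collapse to the labile α-chloro ether isomer. The fallback avoids the chloride altogether. It sets out from 20: acylation (ClCO2Me, pyridine, CH2Cl2, 0 °C) would give the allylic carbonate 2,3-dimethoxy-4-oxocyclobut-2-en-1-yl methyl carbonate F3. Zerovalent palladium ionises this under neutral conditions with loss of CO2 (Tsuji–Trost-type oxidative addition), and its Stille coupling with 18 (Pd2(dba)3, tri(2-furyl)phosphine, DMF, rt to 40 °C) would come back to the route at 22 without passing through 21.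

Step 18. Site selection between the C7 methyl ether and its C6 and C8 neighbours may be incomplete, or the aldehyde may degrade under hot thiolate. The fallback fixes the site by proximity instead of leaving-group ability. It sets out from 25, where the free C8 hydroxyl marks its C7 neighbour. Oxidative demethylation with o-iodoxybenzoic acid (DMF, rt) would give the C7,C8 ortho-quinone F4. Reduction (Na2S2O4, H2O/EtOAc) would give the C7,C8 catechol F5. Selective benzylation of the more acidic and less hindered C7 hydroxyl, para to the ester (BnBr, KHCO3, DMF), would give the C7 benzyl ether F6. Methylation of the C8 hydroxyl (MeI, K2CO3, DMF) would give the C8 methyl ether F7. Reduction (i-Bu2AlH) would give the benzylic alcohol F8, and oxidation (MnO2) the aldehyde F9. Hydrogenolysis of both benzyl ethers (H2, Pd/C, EtOAc) would come back to the route at 30, replacing steps 14 to 18.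

**Further compounds**

F1 | step 12 | methyl (2E,4R)-4-[4-(benzyloxy)-3-methoxyphenyl]-2-iodo-4-[(3S)-5-methoxyoxolan-3-yl]but-2-enoate | COC(=O)/C(I)=C\[C@H](c1ccc(OCc2ccccc2)c(OC)c1)[C@@H]1CC(OC)OC1
F2 | step 12 | methyl (2E,4R)-4-[4-(benzyloxy)-3-methoxyphenyl]-2-(iodozincio)-4-[(3S)-5-methoxyoxolan-3-yl]but-2-enoate | COC(=O)/C([Zn]I)=C\[C@H](c1ccc(OCc2ccccc2)c(OC)c1)[C@@H]1CC(OC)OC1
F3 | step 11 | 2,3-dimethoxy-4-oxocyclobut-2-en-1-yl methyl carbonate | COC(=O)OC1C(OC)=C(OC)C1=O
F4 | step 18 | methyl 2-{(S)-[4-(benzyloxy)-3-methoxyphenyl][(3S)-5-methoxyoxolan-3-yl]methyl}-5-methoxy-3,4-dioxocyclohexa-1,5-diene-1-carboxylate | COC(=O)C1=C([C@H](c2ccc(OCc3ccccc3)c(OC)c2)[C@@H]2CC(OC)OC2)C(=O)C(=O)C(OC)=C1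
F5 | step 18 | methyl 2-{(S)-[4-(benzyloxy)-3-methoxyphenyl][(3S)-5-methoxyoxolan-3-yl]methyl}-3,4-dihydroxy-5-methoxybenzoate | COC(=O)c1cc(OC)c(O)c(O)c1[C@H](c1ccc(OCc2ccccc2)c(OC)c1)[C@@H]1CC(OC)OC1
F6 | step 18 | methyl 4-(benzyloxy)-2-{(S)-[4-(benzyloxy)-3-methoxyphenyl][(3S)-5-methoxyoxolan-3-yl]methyl}-3-hydroxy-5-methoxybenzoate | COC(=O)c1cc(OC)c(OCc2ccccc2)c(O)c1[C@H](c1ccc(OCc2ccccc2)c(OC)c1)[C@@H]1CC(OC)OC1
F7 | step 18 | methyl 4-(benzyloxy)-2-{(S)-[4-(benzyloxy)-3-methoxyphenyl][(3S)-5-methoxyoxolan-3-yl]methyl}-3,5-dimethoxybenzoate | COC(=O)c1cc(OC)c(OCc2ccccc2)c(OC)c1[C@H](c1ccc(OCc2ccccc2)c(OC)c1)[C@@H]1CC(OC)OC1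
F8 | step 18 | (4-(benzyloxy)-2-{(S)-[4-(benzyloxy)-3-methoxyphenyl][(3S)-5-methoxyoxolan-3-yl]methyl}-3,5-dimethoxyphenyl)methanol | OCc1cc(OC)c(OCc2ccccc2)c(OC)c1[C@H](c1ccc(OCc2ccccc2)c(OC)c1)[C@@H]1CC(OC)OC1
F9 | step 18 | 4-(benzyloxy)-2-{(S)-[4-(benzyloxy)-3-methoxyphenyl][(3S)-5-methoxyoxolan-3-yl]methyl}-3,5-dimethoxybenzaldehyde | O=Cc1cc(OC)c(OCc2ccccc2)c(OC)c1[C@H](c1ccc(OCc2ccccc2)c(OC)c1)[C@@H]1CC(OC)OC1
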